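## Structural features

- The target joins two pentasubstituted arenes: an isochroman half (ring A; C1 acetal carbon, O2, C3, C4 bearing the acetyl group, 6-OH, 7-CHO, 8-OMe) and a 6′-oxy-8′-methoxy-3′-methylisoquinoline half.
- The halves are linked twice, by the C3–C7′ bond and the C1–O6′ aryl ether. C1 is therefore a mixed acetal and O2 is the one-atom bridge of a 2,9-dioxabicyclo[3.3.1]nonane whose two three-atom bridges are each fused to an arene (V-shaped).
- C1, C3 and C4 are contiguous along C1–O2–C3–C4. C1 and C3 are bridgeheads and geometrically coupled; C4 is independent. In the 1R,3R,4S target the acetyl group lies on the concave face, syn to the C3–C7′ bond, and H4 on the convex face.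
- C4–H is benzylic and α to the ketone. A model suggests the concave acetyl is the more crowded epimer, so C4 should be set late, kinetically, and not equilibrated afterwards.
- O2–C3–C4–C=O is a β-alkoxy ketone. Retro-oxa-Michael (E1cB) opening would erase C3 as well, and the acetal is acid-labile.
- The methyl ketone and the C1 aldehyde are 1,5-related. Once unmasked under base, acid or ammonia they can condense to a naphthol, a benzopyrylium or a second isoquinoline.
- Both halves carry the same 2-methoxy-4-oxy-benzene-1,3-dicarbon pattern with a carbon substituent at the remaining meta position, so one building block can serve twice.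
- The key step exploits that O2–C3 is a conjugate-addition bond to the enone C3=C4–C(=O)CH3, that C1/O2 is an aldehyde held on the aryl group at C4, and that O6′ sits ortho to C7′. The whole bicycle is then the isomer of a flat, achiral enone.

## Logic of the disconnections

**19 from 18.** The N–O bond is added retrosynthetically. The basic isoquinoline nitrogen would neutralise a chiral Brønsted acid, so it is carried as the N-oxide through the key step. The forward step must remove one oxygen under neutral conditions that leave C4 untouched.

**18 from 15 (key).** The O2–C3 and C1–O6′ bonds are cut and C4–H is removed, which gives the achiral (E)-enone 15 with a free 6′-OH and a free C1 aldehyde. In one sentence: an enantioselective, acid-catalysed transannular hemiacetal oxa-Michael bicyclisation of achiral enone 15. All three stereocentres and both rings of the bicycle disappear; 15 has no sp3 stereocentre. The forward step must select one face of C3, protonate C4 from the convex face, and not reverse.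

**15 from 14.** Two O–Si bonds are cut. The phenols must be freed without acid or free phenoxide, because either could trigger an unselective closure.

**14 from 12 and 13.** The C4–C4a bond (aryl to enone α-carbon) is cut, giving an α-bromo enone and an aryl boronate. This is convergent, needs no aldehyde protection, and gives the cis-diaryl (E) geometry by retention. The 6′-oxygen must stay silylated so that it cannot attack the vinyl–palladium centre.

**12 from 11, and 11 from 8 and 9.** The N–O bond and then the C3=C4 double bond are cut (olefination of the 7′-aldehyde with a brominated acetonyl ylide). The double bond carries no stereocentre, so nothing has to be controlled except E/Z, which the stabilised ylide sets. N-oxidation is placed after the olefination, when no electron-rich aryl aldehyde remains.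

**8 from 6, and 6 from 5.** The pyridine ring is cut at N–C1′ and N–C3′, then the aryl–alkyne bond. Only the aldehyde next to the alkyne can cyclise, which differentiates the two formyl groups of 5 without protection.

**13 from 5.** The C–B bond is cut. The same bromide 5 therefore supplies both halves.

**5 from 4, 4 from 3, 3 from 2, 2 from 1.** In turn: the O–CH3 bond, the formyl C–C bond, the O–Si bond, and two O–H for O–CH3 exchanges. Starting from symmetric 1 removes regiochemical doubt. The diol 2 is desymmetrised by one silylation, the free OH then directs formylation to its only open ortho position, and that OH (now between two formyl groups) is methylated.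

## Other disconnections considered

**Alternative 1: cross-aldol then acetalisation (the first idea).**
- Cut: C3–C4 and the acetal.
- Forward: aldol addition of arylacetone A1 to salicylaldehyde-type aldehyde A2 to give the anti β-hydroxy ketone A3, then acid-mediated closure to 19.
- Why not: A1 is a 2-(2-oxopropyl)benzaldehyde and should self-condense (naphthol or benzopyrylium) under enolising conditions, so it would need masking. The aldol must control regiochemistry (benzylic versus methyl enolate), anti selectivity and absolute configuration with a di-ortho-substituted acceptor. A3 is prone to retro-aldol and to dehydration. The chosen plan makes C3=C4 with no stereochemical demand and uses the dehydrated enone as the substrate.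

**Alternative 2: formal [3+3] annulation onto the phenol.**
- Cut: C3–C7′ and C1–O6′.
- Forward: Friedel–Crafts conjugate addition of isoquinolinol A4 to the vinylogous ester acetal A5, then transacetalisation.
- Why not: the most nucleophilic carbon of A4 is C5′ (ortho to OH, para to OMe, α-position of the bicyclic arene), not C7′, so a blocking group would be needed. A5 needs its own multistep synthesis, and C4 would still have to be set afterwards.

**Alternative 3: ring closure by ketone α-arylation.**
- Cut: C4–C4a.
- Forward: intramolecular Pd-catalysed α-arylation of the cis-2,4-disubstituted benzodioxine bromo ketone A6.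
- Why not: the enolate of A6 has the acetal oxygen as a β-leaving group, so E1cB fragmentation should outrun arylation and destroy C3. The basic medium would also equilibrate C4 toward the convex, non-natural epimer, and methyl versus methylene arylation is a further issue.

Key step: step 12

Remark: the facial preference of the phosphoric acid cannot be derived from first principles; (R)-TRIP is written, and its commercial antipode is used if the induction is opposite. Locants C1–C8a (isochroman half) and 1′–8′ (isoquinoline half) are used throughout.

## Steps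

Step 1
Reactants: 1 4-bromo-2,6-dimethoxybenzaldehyde
Product: 2 4-bromo-2,6-dihydroxybenzaldehyde
Conditions: BBr3 (2.5 equiv), CH2Cl2, −78 → 0 °C; then H2O
Reagents that add atoms: none
Why: Lewis-acid O-demethylation (BBr3 ether cleavage); both methoxy groups are ortho to the formyl group and cleave through the chelated aryloxyborane, and the symmetric product raises no regiochemical question.

Step 2
Reactants: 2 4-bromo-2,6-dihydroxybenzaldehyde
Product: 3 4-bromo-2-hydroxy-6-[(triisopropylsilyl)oxy]benzaldehyde
Conditions: TIPSCl (1.0 equiv), imidazole (1.1 equiv), CH2Cl2, 0 °C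
Reagents that add atoms: chlorotriisopropylsilane, CC(C)[Si](Cl)(C(C)C)C(C)C
Why: O-silylation; the two hydroxyls are equivalent, so this is a desymmetrisation, and a second bulky TIPS group flanking the same formyl group should be disfavoured.

Step 3
Reactants: 3 4-bromo-2-hydroxy-6-[(triisopropylsilyl)oxy]benzaldehyde
Product: 4 4-bromo-2-hydroxy-6-[(triisopropylsilyl)oxy]benzene-1,3-dicarbaldehyde
Conditions: Cl2CHOMe (1.5 equiv), TiCl4 (2.2 equiv), CH2Cl2, −20 → 0 °C; then cold 1 M HCl
Reagents that add atoms: dichloromethyl methyl ether, COC(Cl)Cl; water, O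
Why: Rieche formylation directed ortho by the titanium phenoxide; the only free position ortho to the OH is also para to the silyloxy donor, while the other open position is shielded by TIPS, so the new CHO goes between OH and Br and the OH ends between two formyl groups.

Step 4
Reactants: 4 4-bromo-2-hydroxy-6-[(triisopropylsilyl)oxy]benzene-1,3-dicarbaldehyde
Product: 5 4-bromo-2-methoxy-6-[(triisopropylsilyl)oxy]benzene-1,3-dicarbaldehyde
Conditions: MeI (5 equiv), Ag2O (1.5 equiv), MeCN, rt, dark
Reagents that add atoms: iodomethane, CI
Why: Purdie O-methylation under neutral conditions, chosen so that the electron-poor aryl silyl ether is not cleaved by base; it fixes the methoxy group between the two formyl groups, as both halves of the target require.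

Step 5
Reactants: 5 4-bromo-2-methoxy-6-[(triisopropylsilyl)oxy]benzene-1,3-dicarbaldehyde
Product: 6 2-methoxy-4-(prop-1-yn-1-yl)-6-[(triisopropylsilyl)oxy]benzene-1,3-dicarbaldehyde
Conditions: propyne (1 M in THF, 3 equiv), PdCl2(PPh3)2 (3 mol%), CuI (5 mol%), Et3N, THF, 45 °C, sealed tube
Reagents that add atoms: propyne, CC#C
Why: Sonogashira coupling; the bromide is activated by the ortho and para formyl groups, and aldehydes and the silyl ether tolerate the amine base.

Step 6
Reactants: 6 2-methoxy-4-(prop-1-yn-1-yl)-6-[(triisopropylsilyl)oxy]benzene-1,3-dicarbaldehyde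
Product: 8 8-methoxy-3-methyl-6-[(triisopropylsilyl)oxy]isoquinoline-7-carbaldehyde, via NH aldimine 7 (not isolated)
Conditions: NH4OAc (3 equiv), AgOTf (5 mol%), t-BuOH, 50 °C; aq. NaHCO3 work-up
Reagents that add atoms: ammonium acetate, CC(=O)[O-].[NH4+]
Why: imine condensation followed by silver-catalysed 6-endo-dig aminocyclisation and aromatisation (isoquinoline synthesis from an o-alkynylbenzaldehyde); only the aldehyde next to the alkyne can cyclise, and any imine at the hindered second aldehyde hydrolyses on work-up.

Step 7
Reactants: 8 8-methoxy-3-methyl-6-[(triisopropylsilyl)oxy]isoquinoline-7-carbaldehyde; 9 1-(triphenyl-λ5-phosphanylidene)propan-2-one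
Product: 11 (3Z)-3-bromo-4-{8-methoxy-3-methyl-6-[(triisopropylsilyl)oxy]isoquinolin-7-yl}but-3-en-2-one, via bromo ylide 10 (not isolated)
Conditions: 9 (1.3 equiv), NBS (1.3 equiv), CH2Cl2, −20 °C, 30 min; then 8, toluene, 80 °C
Reagents that add atoms: N-bromosuccinimide, O=C1CCC(=O)N1Br
Why: tandem ylide bromination and Wittig olefination; NBS brominates the stabilised ylide at carbon and the succinimide anion regenerates the ylide 10, which gives the α-bromo enone with aryl trans to acetyl, as stabilised ylides do. NBS is consumed before the electron-rich isoquinoline is added.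

Step 8
Reactants: 11 (3Z)-3-bromo-4-{8-methoxy-3-methyl-6-[(triisopropylsilyl)oxy]isoquinolin-7-yl}but-3-en-2-one
Product: 12 7-[(1Z)-2-bromo-3-oxobut-1-en-1-yl]-8-methoxy-3-methyl-6-[(triisopropylsilyl)oxy]isoquinoline 2-oxide
Conditions: mCPBA (1.1 equiv), CH2Cl2, 0 °C → rt; aq. NaHCO3 wash
Reagents that add atoms: 3-chloroperoxybenzoic acid, OOC(=O)c1cccc(Cl)c1
Why: peracid N-oxidation of the azine; the electron-poor bromo enone is inert, and no electron-rich aryl aldehyde remains that could undergo Dakin oxidation. The N-oxide silences the basic nitrogen for the acid-catalysed key step.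

Step 9
Reactants: 5 4-bromo-2-methoxy-6-[(triisopropylsilyl)oxy]benzene-1,3-dicarbaldehyde
Product: 13 2-methoxy-4-(4,4,5,5-tetramethyl-1,3,2-dioxaborolan-2-yl)-6-[(triisopropylsilyl)oxy]benzene-1,3-dicarbaldehyde
Conditions: B2pin2 (1.2 equiv), PdCl2(dppf) (5 mol%), KOAc (3 equiv), 1,4-dioxane, 85 °C
Reagents that add atoms: bis(pinacolato)diboron, CC1(C)OB(OC1(C)C)B1OC(C)(C)C(C)(C)O1
Why: Miyaura borylation; the acetate-mediated conditions are anhydrous and weakly basic, so both aldehydes and the aryl silyl ether should survive.

Step 10
Reactants: 12 7-[(1Z)-2-bromo-3-oxobut-1-en-1-yl]-8-methoxy-3-methyl-6-[(triisopropylsilyl)oxy]isoquinoline 2-oxide; 13 2-methoxy-4-(4,4,5,5-tetramethyl-1,3,2-dioxaborolan-2-yl)-6-[(triisopropylsilyl)oxy]benzene-1,3-dicarbaldehyde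
Product: 14 7-[(1E)-2-{2,4-diformyl-3-methoxy-5-[(triisopropylsilyl)oxy]phenyl}-3-oxobut-1-en-1-yl]-8-methoxy-3-methyl-6-[(triisopropylsilyl)oxy]isoquinoline 2-oxide
Conditions: SPhos Pd G3 (5 mol%), K3PO4 (2 equiv), THF/H2O (10:1), 40 °C
Reagents that add atoms: none
Why: Suzuki–Miyaura coupling; the α-bromo enone adds oxidatively under mild conditions and couples with retention, placing the two aryl groups cis (E enone). The silyl group on O6′ prevents intramolecular O-vinylation to a benzofuran.

Step 11
Reactants: 14 7-[(1E)-2-{2,4-diformyl-3-methoxy-5-[(triisopropylsilyl)oxy]phenyl}-3-oxobut-1-en-1-yl]-8-methoxy-3-methyl-6-[(triisopropylsilyl)oxy]isoquinoline 2-oxide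
Product: 15 7-[(1E)-2-(2,4-diformyl-5-hydroxy-3-methoxyphenyl)-3-oxobut-1-en-1-yl]-6-hydroxy-8-methoxy-3-methylisoquinoline 2-oxide
Conditions: TBAF (2.2 equiv), AcOH (2.5 equiv), THF, 0 °C; pH 7 buffer work-up
Reagents that add atoms: none
Why: fluoride-mediated desilylation of both aryl silyl ethers; the acetic acid buffer keeps free phenoxide low, so a phenoxide-triggered, unselective closure of the liberated substrate should be suppressed.

Step 12
Reactants: 15 7-[(1E)-2-(2,4-diformyl-5-hydroxy-3-methoxyphenyl)-3-oxobut-1-en-1-yl]-6-hydroxy-8-methoxy-3-methylisoquinoline 2-oxide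
Product: 18 (1R,3R,4S)-2′-N-oxide of the target, via cyclic hemiacetal 16 (not isolated), via bridged enol 17 (not isolated)
Conditions: (R)-TRIP (10 mol%), CH2Cl2/toluene (1:1), 4 Å MS, −20 → 0 °C; quench with Et3N at full conversion
Reagents that add atoms: none
Why: Proposed new method: an enantioselective transannular hemiacetal oxa-Michael bicyclisation, whose closest known reaction types are the hemiacetal/oxa-Michael cyclisation of hydroxy enones with aldehydes (base-mediated, and asymmetric with bifunctional organocatalysts) and chiral phosphoric acid-catalysed asymmetric acetalisations and additions to ortho-quinone-methide-type acceptors. The acid mediates reversible addition of 6′-OH to the C1 aldehyde of the cis-disposed A ring to give hemiacetal 16 (its C1 epimers interconvert by ring opening), activates the enone, whose C3 is made electrophilic by the 6′,8′-dioxygenated aryl group, and delivers the hemiacetal OH to C3 to give enol 17, which tautomerises to 18. Hemiacetalisation closes an eight-membered ring (8-exo-trig), and the single O2–C3 bond then closes the isochroman ring (6-endo-trig) and the 1,3-benzodioxine ring (6-exo-trig) at once. C3 is set by the catalyst, which is expected to hold the hemiacetal OH and the enone carbonyl in a bifunctional hydrogen-bond/ion-pair array inside its 3,3′-aryl pocket and so select one enone face; because 16 racemises faster than it cyclises, this is a dynamic kinetic resolution. C1 is not independent, since only the hemiacetal epimer whose OH lies over C3 can bridge. C4 is set by kinetic protonation of 17 on its open convex face, anti to the isoquinoline bridge, which leaves the acetyl group on the concave face as required. The step needs chemoselectivity for the C1 aldehyde (secured by proximity; the 7-CHO is remote and hydrogen-bonded to 6-OH), a silent nitrogen (secured by the N-oxide) and kinetic control (the product lacks the free 6′-OH that assists ionisation of O2–C3, so reversal and C4 enolisation should be slow at or below 0 °C).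

Step 13
Reactants: 18 (1R,3R,4S)-2′-N-oxide of the target
Product: 19 CNP0584953.1
Conditions: B2pin2 (1.5 equiv), MeCN, 60 °C
Reagents that add atoms: none
Why: deoxygenation of a heteroaromatic N-oxide by oxygen transfer to the B–B bond of a diboron reagent; the conditions are neutral, so the aldehyde, ketone, phenol and acetal should be untouched and C4 should not epimerise.

## Compound list

1 | 4-bromo-2,6-dimethoxybenzaldehyde | COc1cc(Br)cc(OC)c1C=O | starting material
2 | 4-bromo-2,6-dihydroxybenzaldehyde | Oc1cc(Br)cc(O)c1C=O | intermediate
3 | 4-bromo-2-hydroxy-6-[(triisopropylsilyl)oxy]benzaldehyde | CC(C)[Si](Oc1cc(Br)cc(O)c1C=O)(C(C)C)C(C)C | intermediate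
4 | 4-bromo-2-hydroxy-6-[(triisopropylsilyl)oxy]benzene-1,3-dicarbaldehyde | Oc1c(C=O)c(O[Si](C(C)C)(C(C)C)C(C)C)cc(Br)c1C=O | intermediate
5 | 4-bromo-2-methoxy-6-[(triisopropylsilyl)oxy]benzene-1,3-dicarbaldehyde | COc1c(C=O)c(O[Si](C(C)C)(C(C)C)C(C)C)cc(Br)c1C=O | intermediate
6 | 2-methoxy-4-(prop-1-yn-1-yl)-6-[(triisopropylsilyl)oxy]benzene-1,3-dicarbaldehyde | COc1c(C=O)c(O[Si](C(C)C)(C(C)C)C(C)C)cc(C#CC)c1C=O | intermediate
7 | 3-(iminomethyl)-2-methoxy-4-(prop-1-yn-1-yl)-6-[(triisopropylsilyl)oxy]benzaldehyde (NH aldimine, formed in situ) | COc1c(C=O)c(O[Si](C(C)C)(C(C)C)C(C)C)cc(C#CC)c1C=N | intermediate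
8 | 8-methoxy-3-methyl-6-[(triisopropylsilyl)oxy]isoquinoline-7-carbaldehyde | O=Cc1c(OC)c2cnc(C)cc2cc1O[Si](C(C)C)(C(C)C)C(C)C | intermediate
9 | 1-(triphenyl-λ5-phosphanylidene)propan-2-one | CC(=O)C=P(c1ccccc1)(c1ccccc1)c1ccccc1 | starting material
10 | 1-bromo-1-(triphenyl-λ5-phosphanylidene)propan-2-one (bromo ylide, formed in situ) | CC(=O)C(Br)=P(c1ccccc1)(c1ccccc1)c1ccccc1 | intermediate
11 | (3Z)-3-bromo-4-{8-methoxy-3-methyl-6-[(triisopropylsilyl)oxy]isoquinolin-7-yl}but-3-en-2-one | CC(=O)/C(Br)=C/c1c(OC)c2cnc(C)cc2cc1O[Si](C(C)C)(C(C)C)C(C)C | intermediate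
12 | 7-[(1Z)-2-bromo-3-oxobut-1-en-1-yl]-8-methoxy-3-methyl-6-[(triisopropylsilyl)oxy]isoquinoline 2-oxide | CC(=O)/C(Br)=C/c1c(OC)c2c[n+]([O-])c(C)cc2cc1O[Si](C(C)C)(C(C)C)C(C)C | intermediate
13 | 2-methoxy-4-(4,4,5,5-tetramethyl-1,3,2-dioxaborolan-2-yl)-6-[(triisopropylsilyl)oxy]benzene-1,3-dicarbaldehyde | COc1c(C=O)c(O[Si](C(C)C)(C(C)C)C(C)C)cc(B2OC(C)(C)C(C)(C)O2)c1C=O | intermediate
14 | 7-[(1E)-2-{2,4-diformyl-3-methoxy-5-[(triisopropylsilyl)oxy]phenyl}-3-oxobut-1-en-1-yl]-8-methoxy-3-methyl-6-[(triisopropylsilyl)oxy]isoquinoline 2-oxide | CC(=O)/C(=C/c1c(OC)c2c[n+]([O-])c(C)cc2cc1O[Si](C(C)C)(C(C)C)C(C)C)c1cc(O[Si](C(C)C)(C(C)C)C(C)C)c(C=O)c(OC)c1C=O | intermediate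
15 | 7-[(1E)-2-(2,4-diformyl-5-hydroxy-3-methoxyphenyl)-3-oxobut-1-en-1-yl]-6-hydroxy-8-methoxy-3-methylisoquinoline 2-oxide | CC(=O)/C(=C/c1c(OC)c2c[n+]([O-])c(C)cc2cc1O)c1cc(O)c(C=O)c(OC)c1C=O | intermediate
16 | eight-membered cyclic hemiacetal of 15 (O6′–C1 bond formed; C1 epimers interconvert; formed in situ) | CC(=O)C1=Cc2c(OC)c3c[n+]([O-])c(C)cc3cc2OC(O)c2c1cc(O)c(C=O)c2OC | intermediate
17 | (1R,3R)-bridged acetal enol, i.e. 18 with C4=C(OH)CH3 in place of C4H–COCH3 (formed in situ) | COc1c(C=O)c(O)cc2c1[C@H]1Oc3cc4cc(C)[n+]([O-])cc4c(OC)c3[C@H](O1)C2=C(C)O | intermediate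
18 | (1R,3R,4S)-2′-N-oxide of the target (isoquinoline 2-oxide of 19) | COc1c(C=O)c(O)cc2c1[C@H]1Oc3cc4cc(C)[n+]([O-])cc4c(OC)c3[C@H](O1)[C@H]2C(C)=O | intermediate
19 | CNP0584953.1: (1R,3R,4S)-4-acetyl-6-hydroxy-8-methoxyisochroman-7-carbaldehyde bridged through C1–O–C6′ and C3–C7′ to 8′-methoxy-3′-methylisoquinoline | COc1c(C=O)c(O)cc2c1[C@H]1Oc3cc4cc(C)ncc4c(OC)c3[C@H](O1)[C@H]2C(C)=O | target

## Step count and least certain steps

Total: 13 steps. Longest linear sequence: 12 steps (steps 1–8, then 10–13); step 9 is the convergent branch from 5.

**Step 12 (key step).**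
- What may go wrong: insufficient facial discrimination in the O2–C3 bond formation. Causes could be an uncatalysed background closure of 15, or sequestration of the acid by hydrogen bonding to the N-oxide. Erosion is also possible through slow retro-oxa-Michael opening, and acid-catalysed enolisation could move C4 to the convex epimer if the reaction is left too long.
- Fallback (known chemistry): from 15, the same closure is run without asymmetric induction using catalytic camphorsulfonic acid in CH2Cl2 at 0 °C. This should give 18 together with its mirror image, the (1S,3S,4R)-enantiomer of 18 F1. The two are separated by preparative supercritical-fluid chromatography on a polysaccharide chiral stationary phase, and the route is rejoined at 18.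

**Step 3 (Rieche formylation of 3).**
- What may go wrong: loss of the aryl silyl ether under TiCl4/HCl, or low reactivity of the formyl- and bromo-deactivated ring.
- Fallback: the order is inverted. From 2, the Rieche formylation is run on the more electron-rich diol, where symmetry again leaves only one kind of position, to give 4-bromo-2,6-dihydroxybenzene-1,3-dicarbaldehyde F2. The hydroxyl flanked by only one formyl group is then silylated selectively on steric grounds with TIPSCl/imidazole, rejoining the route at 4. The regiochemistry of this silylation would have to be confirmed before going on.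

**Step 7 (bromination/Wittig).**
- What may go wrong: slow olefination, because the aldehyde is flanked by OMe and OTIPS and the bromo ylide is bulky and weakly nucleophilic; prolonged heating could then degrade the ylide.
- Fallback: the olefinating species is changed to a phosphonate carbanion. Diethyl (1-bromo-2-oxopropyl)phosphonate F3 is made from commercial diethyl (2-oxopropyl)phosphonate and NBS, and is used from 8 in a Horner–Wadsworth–Emmons reaction under LiCl/DBU in MeCN. The route is rejoined at 11; an E/Z mixture at this stage would be carried forward and corrected, if needed, by equilibration of 14.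

**Step 10 (Suzuki–Miyaura coupling).**
- What may go wrong: protodeboronation of the ortho-formyl boronate in aqueous base, or premature loss of the 6′-O-silyl group followed by intramolecular O-vinylation at palladium to a benzofuran.
- Fallback: a base-free Stille coupling. From 5, stannylation with hexabutylditin and Pd(PPh3)4 in toluene gives 2-methoxy-4-(tributylstannyl)-6-[(triisopropylsilyl)oxy]benzene-1,3-dicarbaldehyde F4. This is coupled with 12 using Pd2(dba)3, AsPh3 and CuI in DMF at 40 °C, rejoining the route at 14.

## Further compounds

F1 | step 12 | (1S,3S,4R)-enantiomer of 18 | COc1c(C=O)c(O)cc2c1[C@@H]1Oc3cc4cc(C)[n+]([O-])cc4c(OC)c3[C@@H](O1)[C@@H]2C(C)=O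
F2 | step 3 | 4-bromo-2,6-dihydroxybenzene-1,3-dicarbaldehyde | Oc1c(C=O)c(O)cc(Br)c1C=O
F3 | step 7 | diethyl (1-bromo-2-oxopropyl)phosphonate | CCOP(=O)(OCC)C(Br)C(C)=O
F4 | step 10 | 2-methoxy-4-(tributylstannyl)-6-[(triisopropylsilyl)oxy]benzene-1,3-dicarbaldehyde | CCCC[Sn](CCCC)(CCCC)c1cc(O[Si](C(C)C)(C(C)C)C(C)C)c(C=O)c(OC)c1C=O
A1 | alternative 1 | 4-hydroxy-2-methoxy-6-(2-oxopropyl)benzene-1,3-dicarbaldehyde | COc1c(C=O)c(O)cc(CC(C)=O)c1C=O
A2 | alternative 1 | 6-hydroxy-8-methoxy-3-methylisoquinoline-7-carbaldehyde | Cc1cc2cc(O)c(C=O)c(OC)c2cn1
A3 | alternative 1 | (3S,4R)-anti-aldol adduct: 3-(2,4-diformyl-5-hydroxy-3-methoxyphenyl)-4-hydroxy-4-(6-hydroxy-8-methoxy-3-methylisoquinolin-7-yl)butan-2-one | COc1c(C=O)c(O)cc(c1C=O)[C@H](C(C)=O)[C@@H](O)c1c(O)cc2cc(C)ncc2c1OC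
A4 | alternative 2 | 8-methoxy-3-methylisoquinolin-6-ol | Cc1cc2cc(O)cc(OC)c2cn1
A5 | alternative 2 | 4-acetyl-6-hydroxy-1,8-dimethoxy-1H-isochromene-7-carbaldehyde | COc1c(C=O)c(O)cc2c1C(OC)OC=C2C(C)=O
A6 | alternative 3 | (2R,4R)-cis-2-(6-bromo-3-formyl-4-hydroxy-2-methoxyphenyl)-4-(2-oxopropyl)-4H-1,3-dioxine fused at its 5,6-bond to C7′–C6′ of 8′-methoxy-3′-methylisoquinoline | COc1c(C=O)c(O)cc(Br)c1[C@H]1Oc2cc3cc(C)ncc3c(OC)c2[C@@H](CC(C)=O)O1
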